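## Structural features

The target 20 is an aryldihydronaphthalene lignan diol. A 6,7,8-trimethoxybenzo ring (ring A, C4a to C8a) is fused to a 1,2-dihydronaphthalene ring (ring B, C1 to C4). C1 carries a 3,4-dimethoxyphenyl group (ring C), and C2 and C3 carry hydroxymethyl groups (C9 on C2, C10 on C3). The only stereocentres, C1 (R, doubly benzylic) and C2 (S, allylic), are adjacent and trans, and the C1 aryl group sits in the crowded peri position next to the C8 methoxy group. The C3=C4 double bond is conjugated with ring A only; acid or base can move it to C1=C2 (conjugated with both rings), which erases both stereocentres, and oxidants aromatise ring B. C10–OH is a primary cinnamyl-type alcohol that can ionise under acid, and with C9–OH it forms a 1,4-diol that can then close to a cyclic ether. The real difficulty is to set the trans C1/C2 pair in one absolute sense and then finish ring B with the double bond exactly at C3=C4 without equilibrating conditions. The key step uses the fact that C4 is a CH bonded to C4a of ring A and to C3, which itself bears a CH2–O group. If the C4–C4a bond is made by shifting C4a from C3 onto a CH2 group, ring B derives from an indane whose benzylic carbon is quaternary and bears two CH2–O arms, one becoming C4 and the other C10.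

## Logic of the disconnections

20 to 19 to 18: only heteroatom bonds are cut (O–Si at C9, O–S at C10). The key step leaves C10 as a sulfate monoester and needs the C9 oxygen masked, so the end game is two deprotections. Nothing is gained in skeleton. The forward steps must break S–O and Si–O without ionising the allylic C10–O bond or moving the C3=C4 double bond.

18 to 17: the C4–C4a bond is cut and C4a is re-attached to C3. Ring B contracts to a five-membered ring, the double bond disappears, and C4 and C10 become the two CH2–O arms of a six-membered cyclic sulfate on a quaternary carbon. The gain is large: the trisubstituted styrene is gone, the quaternary carbon needs no selectivity between its arms, and the two stereocentres sit on a cyclopentane. The demand is an aryl-assisted ionisation of a primary C–O bond, migration of ring A in preference to C2, and proton loss from C4 only.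

17 to 15: two S–O bonds are cut, leaving a 2,2-disubstituted propane-1,3-diol. The forward step must form a cyclic sulfate in the presence of two electron-rich arenes and a silyl ether.

15 to 13 plus 8: one C–CH2OH bond at the quaternary carbon is cut and the other arm is raised to the aldehyde level. The quaternary carbon then comes from a tertiary aldehyde, whose configuration at that carbon is irrelevant. The demand is an aldehyde with exactly one α-hydrogen and a silyl ether that stands aqueous hydroxide.

13 to 11: the C–CHO bond is cut (one-carbon homologation of a ketone). This returns to a carbonyl group that also activates C2. The forward olefination must work on a hindered, enolisable ketone with a β-silyloxy group, without epimerisation or elimination.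

11 to 10 to 7 plus 8: the O–Si bond and then the C2–C9 bond are cut (aldol with 8). C2 is set trans to the aryl group by substrate control. The demand is an enolate equivalent made under conditions that do not allow a 1,3-proton shift in the indene-type enol derivative, with mono-addition and no dehydration.

7 to 5: the C3–H and C2–H pair is removed, giving a planar enone. This is the only catalyst-controlled stereocentre of the route. The demand is high facial selectivity at a β-aryl carbon next to a peri methoxy group, without 1,2-reduction.

5 to 4 to 3 to 1 plus 2: the dehydrogenation is reversed, the ring-closing C–C bond to ring A is cut (electrocyclisation in the forward sense), and the enone C=C bond is cut (aldol condensation). Regiochemistry is unambiguous because the two ortho positions of the aroyl ring in 3 are equivalent. The demand is a strong-acid ring closure next to a methoxy group.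

## Other disconnections considered

Alternative 1: The cut removes C2–C3 and C1–C8a. It leads to the mixed diester A1, in which a 4-hydroxy-3-methoxycinnamoyl and a 4-hydroxy-3,5-dimethoxycinnamoyl unit are held on a C2-symmetric acetonide diol of the enantiomeric series that gives the (1R,2S) product. In the forward step FeCl3 oxidises both phenols by one electron and the radicals join at the carbons β to the rings inside a ten-membered dilactone. One quinone methide then tautomerises back to a cinnamate, and its dimethoxy-substituted ring attacks the other quinone methide carbon to give A2.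
- In favour: two C–C bonds, ring B with C3=C4 in place and both stereocentres arise in one step. The tether enforces cross-coupling and can pass on absolute configuration. Only O-methylation and a hydride reduction, which also releases the tether, remain.
- Against: the 3-methoxy half has other coupling positions open. Ring B can close in either sense, which would exchange the roles of ring A and ring C. The induction must be relayed from a remote acetonide through a medium ring. The phenolic product is easily oxidised further.
- Comparison: on step economy and bonds formed per step this alternative is better than the chosen plan (roughly half the steps). On structure the chosen plan is more secure, because 1 and 2 fix which ring is A and which is C, and one catalyst-controlled step plus substrate relay fixes configuration. On mechanism both close ring B by attack of a cationic carbon on an electron-rich ring. The alternative must select among several radical and cationic channels, whereas the chosen plan has one assisted ionisation to control.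

Alternative 2: The cut removes C1–C2. The precursor A3 is an (E)-arylidene succinate with a methyl ester on C3, an N-acyl 4-benzyloxazolidinone on the C2 side, and a diarylmethyl methyl ether at C1 as either epimer. In the forward step TiCl4 and i-Pr2NEt form the titanium enolate and ionise the methyl ether. The enolate carbon then attacks the diarylmethyl cation and closes ring B to give A4.
- In favour: both C1 epimers pass through one planar cation, the auxiliary fixes C2, and trans C1 follows from the approach. The cation is well stabilised and the enolate well understood. One hydride reduction turns both carbonyl groups into C9 and C10 and releases the auxiliary.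
- Against: the enolisable CH2 of A3 is also allylic to the unsaturated ester, so an extended enolate or double-bond migration is possible. In A4 the C2–H is α to the imide and allylic, so base could epimerise it or move the alkene to C1=C2. A stoichiometric auxiliary is needed.
- Comparison: on mechanism this alternative is the equal or the better of the chosen plan, since a diarylmethyl cation forms more readily than an aryl-bridged primary centre. On step economy it is better (about eight or nine steps, one reduction at the end). On structure it sets both stereocentres late and at once. The chosen plan sets them early by catalysis and must carry them through eight steps, but it keeps no enolisable stereocentre next to a carbonyl group after step 7.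

Alternative 3: The cut removes C2–C3 and C4–C4a. The precursor is the (E)-3,3-diarylallyl propiolate A5, with ring A trans to the CH2O tether. On heating, ring A and the C1=C2 bond act as diene and the alkyne as dienophile. A proton then moves from C4a to C1 to restore ring A, which gives the lactone A6.
- In favour: it is the shortest plan (about six steps with the final lactone reduction). Ring B and the lactone form together, C9 and C10 are both present, and no metal is needed.
- Against: the aryl group trans to the tether becomes ring A, so a geometrically pure trisubstituted alkene with two similar aryl groups is required. The dearomatised intermediate can lose hydrogen to give the arylnaphthalene. C1 is set in a proton transfer after the cycloaddition, so cis or trans is not fixed by the pericyclic step. There is no source of absolute configuration.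
- Comparison: on step economy and bond count per step it is better than the chosen plan. It forms the same C4–C4a bond as the chosen key step. On stereochemistry it is weaker, and for a single-enantiomer target that decides against it; the chosen plan controls both the relative and the absolute configuration by design.

Key step: step 10

Remarks before the steps:
- (a) The facial sense of the copper hydride reduction in step 4 is assumed. (R)-DTBM-SEGPHOS is written; its mirror image is to be used if a pilot run shows that the (S)-ketone forms.
- (b) The structures of 17 and 18 are consistent with 20 atom for atom: the aryl-bearing carbon is R and its neighbour S in all three. The two CH2–O arms of 17 are diastereotopic, not identical, but lead to the same cation.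
- (c) Formaldehyde is counted as starting material 8 and used as its 37% aqueous solution.

## Route

Step 1
Reactants: 1 3',4',5'-trimethoxyacetophenone; 2 veratraldehyde (3,4-dimethoxybenzaldehyde)
Product: 3 (E)-3-(3,4-dimethoxyphenyl)-1-(3,4,5-trimethoxyphenyl)prop-2-en-1-one
Conditions: KOH (aq., 0.5 equiv), MeOH, rt
Reagents that add atoms: none
Why: Claisen–Schmidt condensation; only the methyl ketone can enolise and the aldehyde cannot self-condense, and dehydration of the aldol gives the conjugated (E)-enone.

Step 2
Reactants: 3
Product: 4 rac-3-(3,4-dimethoxyphenyl)-4,5,6-trimethoxy-2,3-dihydro-1H-inden-1-one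
Conditions: CF3CO2H, 120 °C, sealed tube
Reagents that add atoms: none
Why: Nazarov cyclisation of an aryl vinyl ketone: the O-protonated enone closes onto the ring carbon ortho to the acyl group (para to a methoxy group) and rearomatises. The two ortho positions are equivalent, so only one constitution can form; the new stereocentre is racemic and is removed in step 3.

Step 3
Reactants: 4
Product: 5 3-(3,4-dimethoxyphenyl)-4,5,6-trimethoxy-1H-inden-1-one
Conditions: DDQ, 1,4-dioxane, reflux
Reagents that add atoms: none
Why: Quinone dehydrogenation: hydride is abstracted from the doubly benzylic C3, which is activated by the electron-rich aryl group, and C2 loses a proton. This gives the stable 3-arylindenone and removes the uncontrolled stereocentre so that it can be reset by a catalyst.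

Step 4
Reactants: 5
Product: 7 (3R)-3-(3,4-dimethoxyphenyl)-4,5,6-trimethoxy-2,3-dihydro-1H-inden-1-one, via diethoxymethylsilyl enol ether 6 (not isolated)
Conditions: Cu(OAc)2·H2O (3 mol%), (R)-DTBM-SEGPHOS (3 mol%), (EtO)2MeSiH, toluene, 0 °C; then 1 M HCl, THF, rt
Reagents that add atoms: none
Why: Asymmetric conjugate reduction by a bisphosphine copper hydride, a known reaction of β-aryl cyclopentenones. Hydride adds to C3 on the face selected by the ligand and sets C3 as R; the enolate is silylated, which regenerates the hydride and shields the carbonyl group from 1,2-reduction until the acidic work-up. Isolating 7 allows the enantiomeric purity to be checked and raised by recrystallisation.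

Step 5
Reactants: 7; 8 formaldehyde (37% aqueous solution)
Product: 10 (2R,3R)-3-(3,4-dimethoxyphenyl)-2-(hydroxymethyl)-4,5,6-trimethoxy-2,3-dihydro-1H-inden-1-one, via trimethylsilyl enol ether 9 (not isolated)
Conditions: Me3SiCl, THF, −78 °C, LiN(SiMe3)2 (1.0 equiv, added last); then Yb(OTf)3 (10 mol%), 37% aq. HCHO, THF, rt
Reagents that add atoms: none
Why: Mukaiyama aldol hydroxymethylation of a silyl enol ether with aqueous formaldehyde under a water-tolerant Lewis acid. Formaldehyde adds to C2 on the face away from the C3 aryl group, giving the trans (2R,3R) product, which is also the more stable epimer, without dehydration or double addition. The enol ether is made with no excess base and no amine, so the indene-type C–H at the aryl-bearing carbon cannot undergo a 1,3-proton shift that would erase that centre.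

Step 6
Reactants: 10
Product: 11 (2R,3R)-3-(3,4-dimethoxyphenyl)-4,5,6-trimethoxy-2-{[tri(propan-2-yl)silyl]oxymethyl}-2,3-dihydro-1H-inden-1-one
Conditions: i-Pr3SiCl, imidazole, DMF, rt
Reagents that add atoms: chlorotri(propan-2-yl)silane, CC(C)[Si](Cl)(C(C)C)C(C)C
Why: Silylation of the primary alcohol. The triisopropylsilyl ether is chosen because it stands aqueous hydroxide in step 8, migrates slowly, and has a hindered, weakly nucleophilic oxygen that should not intervene in step 10.

Step 7
Reactants: 11
Product: 13 (2S,3R)-3-(3,4-dimethoxyphenyl)-4,5,6-trimethoxy-2-{[tri(propan-2-yl)silyl]oxymethyl}-2,3-dihydro-1H-indene-1-carbaldehyde (both C1 epimers), via methyl enol ether 12 (not isolated)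
Conditions: Ph3P(CH2OMe)Cl (2.2 equiv), KN(SiMe3)2 (2.0 equiv), THF, 0 °C to rt; then 2 M HCl, THF, rt
Reagents that add atoms: (methoxymethyl)triphenylphosphonium chloride, COC[P+](c1ccccc1)(c1ccccc1)c1ccccc1.[Cl-]; water, O
Why: Wittig methoxymethylenation followed by hydrolysis of the enol ether, a standard one-carbon homologation of ketones to aldehydes. The base is the limiting reagent, so no free amide is left to enolise 11. The configuration at C1 does not matter because that carbon becomes quaternary with two identical arms in step 8.

Step 8
Reactants: 13; 8 formaldehyde (37% aqueous solution)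
Product: 15 [(2S,3R)-3-(3,4-dimethoxyphenyl)-4,5,6-trimethoxy-2-{[tri(propan-2-yl)silyl]oxymethyl}-2,3-dihydro-1H-indene-1,1-diyl]dimethanol, via hydroxy aldehyde 14 (not isolated)
Conditions: 37% aq. HCHO (excess), KOH, MeOH/THF, rt to 50 °C
Reagents that add atoms: none
Why: Tollens reaction: the aldehyde, which has a single α-hydrogen, undergoes aldol addition to formaldehyde to build the quaternary carbon, and the resulting aldehyde cannot dehydrate. A crossed Cannizzaro hydride transfer from formaldehyde then reduces it to the 1,3-diol. Both C1 epimers of 13 converge, and C2 and C3 are not acidic under these conditions.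

Step 9
Reactants: 15
Product: 17 (2'S,3'R)-3'-(3,4-dimethoxyphenyl)-4',5',6'-trimethoxy-2'-{[tri(propan-2-yl)silyl]oxymethyl}-2',3'-dihydrospiro[1,3,2-dioxathiane-5,1'-indene] 2,2-dioxide, via cyclic sulfite 16 (not isolated)
Conditions: SOCl2, Et3N, CH2Cl2, 0 °C; then RuCl3·xH2O (1 mol%), NaIO4, MeCN/H2O, 0 °C, short contact
Reagents that add atoms: thionyl chloride, O=S(Cl)Cl; sodium periodate, [Na+].[O-]I(=O)(=O)=O
Why: Cyclic sulfite formation and RuO4-catalysed oxidation to the cyclic sulfate. A 2,2-disubstituted propane-1,3-diol closes the six-membered ring readily, and oxidation at sulfur is much faster than attack of RuO4 on methoxyarenes at 0 °C.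

Step 10
Reactants: 17
Product: 18 [(3S,4R)-4-(3,4-dimethoxyphenyl)-5,6,7-trimethoxy-3-{[tri(propan-2-yl)silyl]oxymethyl}-3,4-dihydronaphthalen-2-yl]methyl hydrogen sulfate (kept as its 2,6-di-tert-butyl-4-methylpyridinium salt)
Conditions: 2,6-di-tert-butyl-4-methylpyridine (1.2 equiv), (CF3)2CHOH, 60 °C
Reagents that add atoms: none
Why: In the ionising, non-nucleophilic solvent one CH2–O bond of the cyclic sulfate breaks only with help from ring A: the ring-fusion carbon attached to the spiro centre bridges to the departing CH2 (aryl-assisted ionisation through a bridged arenium ion), its old bond to the spiro carbon opens, and the charge arrives on the former spiro carbon as a tertiary cation bearing the CH2OSO3− arm. Loss of a proton from the new benzylic CH2 to the hindered pyridine gives the C3=C4 double bond conjugated with ring A. The closest known reaction types are the solvolytic neophyl rearrangement of 2-aryl-2-methylpropyl sulfonates and the aryl-shift ring enlargement of 1-methylideneindanes to 2-tetralones by trivalent iodine reagents; here a cyclic sulfate serves as the leaving group. Ring B is closed by ring enlargement (the exocyclic CH2 is inserted between the spiro carbon and ring A through a three-membered bridged transition structure), not by an end-to-end cyclisation. No stereocentre is formed, and the two existing ones are not part of the breaking or forming bonds, so they keep their configuration. Aryl rather than C2-alkyl migration is needed; a primary neopentyl-type centre ionises only with π participation, ring A has a methoxy group para to the migrating carbon, and in the chair conformer with the aryl carbon equatorial on the dioxathiane it is antiperiplanar to both C–O bonds. Elimination towards C4 rather than C2 is favoured by the benzylic C–H and by styrene conjugation, the buffer prevents acid-catalysed equilibration of the alkene, and the bulky silyl ether oxygen is a poor competitor for the ionising carbon. The two diastereotopic arms give the same cation, and the sulfate monoanion left on C10 is a poor leaving group, so the allylic position does not ionise further.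

Step 11
Reactants: 18
Product: 19 [(3S,4R)-4-(3,4-dimethoxyphenyl)-5,6,7-trimethoxy-3-{[tri(propan-2-yl)silyl]oxymethyl}-3,4-dihydronaphthalen-2-yl]methanol
Conditions: H2SO4 (cat.), H2O (2 equiv), THF, rt; then NaHCO3
Reagents that add atoms: none
Why: Acid-catalysed hydrolysis of a sulfate monoester in a moist ether solvent goes by S–O fission, so the allylic C10–O bond and its oxygen are retained. The silyl ether on C9 is kept during this step so that the C9 oxygen cannot close a cyclic ether onto C10.

Step 12
Reactants: 19
Product: 20 [(1R,2S)-1-(3,4-dimethoxyphenyl)-6,7,8-trimethoxy-1,2-dihydronaphthalene-2,3-diyl]dimethanol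
Conditions: Bu4NF, AcOH (1 equiv each), THF, 0 °C to rt
Reagents that add atoms: none
Why: Fluoride cleavage of the silyl ether. Acetic acid buffers the alkoxide so that the C3=C4 double bond is not moved towards C1=C2 by base, and no acid is present that could ionise the allylic alcohol.

## Compound list

1 | 3',4',5'-trimethoxyacetophenone | CC(=O)c1cc(OC)c(OC)c(OC)c1 | starting material
2 | veratraldehyde (3,4-dimethoxybenzaldehyde) | COc1ccc(C=O)cc1OC | starting material
3 | (E)-3-(3,4-dimethoxyphenyl)-1-(3,4,5-trimethoxyphenyl)prop-2-en-1-one | COc1ccc(/C=C/C(=O)c2cc(OC)c(OC)c(OC)c2)cc1OC | intermediate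
4 | rac-3-(3,4-dimethoxyphenyl)-4,5,6-trimethoxy-2,3-dihydro-1H-inden-1-one | COc1ccc(C2CC(=O)c3cc(OC)c(OC)c(OC)c32)cc1OC | intermediate
5 | 3-(3,4-dimethoxyphenyl)-4,5,6-trimethoxy-1H-inden-1-one | COc1ccc(C2=CC(=O)c3cc(OC)c(OC)c(OC)c32)cc1OC | intermediate
6 | (1R)-3-[diethoxy(methyl)silyl]oxy-1-(3,4-dimethoxyphenyl)-5,6,7-trimethoxy-1H-indene | COc1ccc([C@@H]2c3c(cc(OC)c(OC)c3OC)C(O[Si](C)(OCC)OCC)=C2)cc1OC | intermediate (not isolated)
7 | (3R)-3-(3,4-dimethoxyphenyl)-4,5,6-trimethoxy-2,3-dihydro-1H-inden-1-one | COc1ccc([C@@H]2c3c(cc(OC)c(OC)c3OC)C(=O)C2)cc1OC | intermediate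
8 | formaldehyde | C=O | starting material
9 | (1R)-1-(3,4-dimethoxyphenyl)-5,6,7-trimethoxy-3-(trimethylsilyloxy)-1H-indene | COc1ccc([C@@H]2c3c(cc(OC)c(OC)c3OC)C(O[Si](C)(C)C)=C2)cc1OC | intermediate (not isolated)
10 | (2R,3R)-3-(3,4-dimethoxyphenyl)-2-(hydroxymethyl)-4,5,6-trimethoxy-2,3-dihydro-1H-inden-1-one (2,3-trans) | COc1ccc([C@@H]2c3c(cc(OC)c(OC)c3OC)C(=O)[C@H]2CO)cc1OC | intermediate
11 | (2R,3R)-3-(3,4-dimethoxyphenyl)-4,5,6-trimethoxy-2-{[tri(propan-2-yl)silyl]oxymethyl}-2,3-dihydro-1H-inden-1-one | COc1ccc([C@@H]2c3c(cc(OC)c(OC)c3OC)C(=O)[C@H]2CO[Si](C(C)C)(C(C)C)C(C)C)cc1OC | intermediate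
12 | (2S,3R)-3-(3,4-dimethoxyphenyl)-1-(methoxymethylidene)-4,5,6-trimethoxy-2-{[tri(propan-2-yl)silyl]oxymethyl}-2,3-dihydro-1H-indene (E/Z mixture) | COc1ccc([C@@H]2c3c(cc(OC)c(OC)c3OC)C(=COC)[C@H]2CO[Si](C(C)C)(C(C)C)C(C)C)cc1OC | intermediate (not isolated)
13 | (2S,3R)-3-(3,4-dimethoxyphenyl)-4,5,6-trimethoxy-2-{[tri(propan-2-yl)silyl]oxymethyl}-2,3-dihydro-1H-indene-1-carbaldehyde (both C1 epimers) | COc1ccc([C@@H]2c3c(cc(OC)c(OC)c3OC)C(C=O)[C@H]2CO[Si](C(C)C)(C(C)C)C(C)C)cc1OC | intermediate
14 | (2S,3R)-3-(3,4-dimethoxyphenyl)-1-(hydroxymethyl)-4,5,6-trimethoxy-2-{[tri(propan-2-yl)silyl]oxymethyl}-2,3-dihydro-1H-indene-1-carbaldehyde (both C1 epimers) | COc1ccc([C@@H]2c3c(cc(OC)c(OC)c3OC)C(CO)(C=O)[C@H]2CO[Si](C(C)C)(C(C)C)C(C)C)cc1OC | intermediate (not isolated)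
15 | [(2S,3R)-3-(3,4-dimethoxyphenyl)-4,5,6-trimethoxy-2-{[tri(propan-2-yl)silyl]oxymethyl}-2,3-dihydro-1H-indene-1,1-diyl]dimethanol | COc1ccc([C@@H]2c3c(cc(OC)c(OC)c3OC)C(CO)(CO)[C@H]2CO[Si](C(C)C)(C(C)C)C(C)C)cc1OC | intermediate
16 | (2'S,3'R)-3'-(3,4-dimethoxyphenyl)-4',5',6'-trimethoxy-2'-{[tri(propan-2-yl)silyl]oxymethyl}-2',3'-dihydrospiro[1,3,2-dioxathiane-5,1'-indene] 2-oxide (cyclic sulfite, sulfur epimers) | COc1ccc([C@@H]2c3c(cc(OC)c(OC)c3OC)C3(COS(=O)OC3)[C@H]2CO[Si](C(C)C)(C(C)C)C(C)C)cc1OC | intermediate (not isolated)
17 | (2'S,3'R)-3'-(3,4-dimethoxyphenyl)-4',5',6'-trimethoxy-2'-{[tri(propan-2-yl)silyl]oxymethyl}-2',3'-dihydrospiro[1,3,2-dioxathiane-5,1'-indene] 2,2-dioxide (cyclic sulfate) | COc1ccc([C@@H]2c3c(cc(OC)c(OC)c3OC)C3(COS(=O)(=O)OC3)[C@H]2CO[Si](C(C)C)(C(C)C)C(C)C)cc1OC | intermediate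
18 | [(3S,4R)-4-(3,4-dimethoxyphenyl)-5,6,7-trimethoxy-3-{[tri(propan-2-yl)silyl]oxymethyl}-3,4-dihydronaphthalen-2-yl]methyl hydrogen sulfate | COc1ccc([C@@H]2c3c(cc(OC)c(OC)c3OC)C=C(COS(=O)(=O)O)[C@H]2CO[Si](C(C)C)(C(C)C)C(C)C)cc1OC | intermediate
19 | [(3S,4R)-4-(3,4-dimethoxyphenyl)-5,6,7-trimethoxy-3-{[tri(propan-2-yl)silyl]oxymethyl}-3,4-dihydronaphthalen-2-yl]methanol | COc1ccc([C@@H]2c3c(cc(OC)c(OC)c3OC)C=C(CO)[C@H]2CO[Si](C(C)C)(C(C)C)C(C)C)cc1OC | intermediate
20 | [(1R,2S)-1-(3,4-dimethoxyphenyl)-6,7,8-trimethoxy-1,2-dihydronaphthalene-2,3-diyl]dimethanol | COc1ccc([C@@H]2c3c(cc(OC)c(OC)c3OC)C=C(CO)[C@H]2CO)cc1OC | target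

## Step count and least certain steps

Total step count: 12. Longest linear sequence: 12 steps (from 1 or 2 to 20).

Step 10 (key step). The ionisation may be slow or misdirected. The methoxy group para to the migrating carbon is flanked by two others and twisted out of conjugation, and the five-membered ring holds the migrating carbon in a less than ideal geometry for bridging, so participation by ring A may be weak. Competing processes would then be:
- migration of the C2 ring bond;
- capture of the ionising CH2 by the silyl ether oxygen or by ring C;
- proton loss towards C2;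
- later movement of the double bond into conjugation with both rings.

The fallback reaches the same C4–C4a bond by a known aryl-shift ring enlargement and sets out from 11. Methylenation of the ketone with Cp2TiMe2 in toluene at 70 °C would give the methylidene indane F1. Treatment with PhI(OH)OTs in 95% MeOH at rt would add the iodine reagent to the terminal carbon and methanol to the benzylic carbon, and loss of iodobenzene with migration of ring A would give the 2-tetralone F2. Enolisation towards the benzylic CH2 with KN(SiMe3)2 and PhNTf2 at −78 °C would give the enol triflate F3. Carbonylation with Pd(OAc)2, 1,3-bis(diphenylphosphino)propane, CO, MeOH and Et3N would give the unsaturated methyl ester F4. Reduction with i-Bu2AlH in CH2Cl2 at −78 °C returns to the route at 19.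

Step 11. Under acid the allylic C10–O bond may break instead of the S–O bond. The resulting cinnamyl-type cation could undergo allylic transposition, closure of a cyclic ether by the C9 oxygen with loss of the silyl group, or alkylation of an arene. The fallback sets out from 18 and avoids acid. Silyl-transfer desulfation with N,O-bis(trimethylsilyl)acetamide in pyridine at 60 °C, a known reaction of primary sulfate monoesters, would give the trimethylsilyl ether F5 and pass SO3 to pyridine. Bu4NF with AcOH then removes both silyl groups and returns to the route at 20.

Step 7. Olefination of the hindered, α-branched ketone may be slow enough for enolisation to compete, with epimerisation at C2 or β-elimination of the silyloxy group. The fallback sets out from 11 and uses a smaller nucleophile that adds irreversibly at low temperature. Corey–Chaykovsky methylene transfer with Me3SI and KN(SiMe3)2 in THF at −10 °C would give the spiro-epoxide F6. Meinwald rearrangement with MgBr2·OEt2 in CH2Cl2 (opening at the benzylic carbon, then a 1,2-hydride shift) returns to the route at 13.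

Step 4. Three things could lower the outcome here:
- facial selectivity may be poor because the peri methoxy group twists the aryl group;
- some 1,2-reduction may occur;
- enantiomeric purity may erode by a 1,3-proton shift in the indene-type silyl enol ether 6.

The fallback sets out from 4 and omits step 3. Kinetic resolution by asymmetric transfer hydrogenation would use RuCl(p-cymene)[(S,S)-TsDPEN] (or its mirror image, whichever consumes the (S)-ketone) with the HCO2H/Et3N azeotrope. It would reduce the unwanted enantiomer to the cis-indanol F7 and leave the (R)-ketone, which is separated by chromatography and returns to the route at 7. At most half of the material is retained.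

Step 9. The methoxy-rich rings may be degraded by RuO4 during the sulfite oxidation. The fallback sets out from 15 and transfers the sulfonyl group directly without an oxidant: 1,1'-sulfonyldiimidazole and NaH in THF at −20 °C. It returns to the route at 17 and makes no new compound (F0).

## Further compounds

F1 | step 10 | (2S,3R)-3-(3,4-dimethoxyphenyl)-4,5,6-trimethoxy-1-methylidene-2-{[tri(propan-2-yl)silyl]oxymethyl}-2,3-dihydro-1H-indene | COc1ccc([C@@H]2c3c(cc(OC)c(OC)c3OC)C(=C)[C@H]2CO[Si](C(C)C)(C(C)C)C(C)C)cc1OC
F2 | step 10 | (3R,4R)-4-(3,4-dimethoxyphenyl)-5,6,7-trimethoxy-3-{[tri(propan-2-yl)silyl]oxymethyl}-3,4-dihydronaphthalen-2(1H)-one | COc1ccc([C@@H]2c3c(cc(OC)c(OC)c3OC)CC(=O)[C@H]2CO[Si](C(C)C)(C(C)C)C(C)C)cc1OC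
F3 | step 10 | (3R,4R)-4-(3,4-dimethoxyphenyl)-5,6,7-trimethoxy-3-{[tri(propan-2-yl)silyl]oxymethyl}-3,4-dihydronaphthalen-2-yl trifluoromethanesulfonate | COc1ccc([C@@H]2c3c(cc(OC)c(OC)c3OC)C=C(OS(=O)(=O)C(F)(F)F)[C@H]2CO[Si](C(C)C)(C(C)C)C(C)C)cc1OC
F4 | step 10 | methyl (3S,4R)-4-(3,4-dimethoxyphenyl)-5,6,7-trimethoxy-3-{[tri(propan-2-yl)silyl]oxymethyl}-3,4-dihydronaphthalene-2-carboxylate | COc1ccc([C@@H]2c3c(cc(OC)c(OC)c3OC)C=C(C(=O)OC)[C@H]2CO[Si](C(C)C)(C(C)C)C(C)C)cc1OC
F5 | step 11 | {[(3S,4R)-4-(3,4-dimethoxyphenyl)-5,6,7-trimethoxy-3-{[tri(propan-2-yl)silyl]oxymethyl}-3,4-dihydronaphthalen-2-yl]methoxy}trimethylsilane | COc1ccc([C@@H]2c3c(cc(OC)c(OC)c3OC)C=C(CO[Si](C)(C)C)[C@H]2CO[Si](C(C)C)(C(C)C)C(C)C)cc1OC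
F6 | step 7 | (2'R,3'R)-3'-(3,4-dimethoxyphenyl)-4',5',6'-trimethoxy-2'-{[tri(propan-2-yl)silyl]oxymethyl}-2',3'-dihydrospiro[oxirane-2,1'-indene] (both epimers at the spiro carbon) | COc1ccc([C@@H]2c3c(cc(OC)c(OC)c3OC)C3(CO3)[C@H]2CO[Si](C(C)C)(C(C)C)C(C)C)cc1OC
F7 | step 4 | (1S,3S)-3-(3,4-dimethoxyphenyl)-4,5,6-trimethoxy-2,3-dihydro-1H-inden-1-ol (cis) | COc1ccc([C@H]2c3c(cc(OC)c(OC)c3OC)[C@@H](O)C2)cc1OC
F0 | step 9 | none | none
A1 | alternative 1 | (trans-2,2-dimethyl-1,3-dioxolane-4,5-diyl)bis(methylene) mixed diester with (E)-3-(4-hydroxy-3,5-dimethoxyphenyl)prop-2-enoic acid and (E)-3-(4-hydroxy-3-methoxyphenyl)prop-2-enoic acid (one enantiomer; tether stereochemistry not shown here or in A2) | COc1cc(/C=C/C(=O)OCC2OC(C)(C)OC2COC(=O)/C=C/c2ccc(O)c(OC)c2)cc(OC)c1O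
A2 | alternative 1 | ten-membered dilactone of (1R,2S)-7-hydroxy-1-(4-hydroxy-3-methoxyphenyl)-6,8-dimethoxy-1,2-dihydronaphthalene-2,3-dicarboxylic acid with trans-2,2-dimethyl-1,3-dioxolane-4,5-dimethanol | Oc1ccc([C@@H]2c3c(cc(OC)c(O)c3OC)C=C4C(=O)OCC5OC(C)(C)OC5COC(=O)[C@@H]24)cc1OC
A3 | alternative 2 | methyl (E)-4-[(4S)-4-benzyl-2-oxo-1,3-oxazolidin-3-yl]-2-({2-[(3,4-dimethoxyphenyl)(methoxy)methyl]-3,4,5-trimethoxyphenyl}methylidene)-4-oxobutanoate (both epimers at the methoxy-bearing carbon) | COc1ccc(C(OC)c2c(/C=C(\CC(=O)N3[C@@H](Cc4ccccc4)COC3=O)C(=O)OC)cc(OC)c(OC)c2OC)cc1OC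
A4 | alternative 2 | methyl (3S,4R)-3-{[(4S)-4-benzyl-2-oxo-1,3-oxazolidin-3-yl]carbonyl}-4-(3,4-dimethoxyphenyl)-5,6,7-trimethoxy-3,4-dihydronaphthalene-2-carboxylate | COc1ccc([C@@H]2c3c(cc(OC)c(OC)c3OC)C=C(C(=O)OC)[C@H]2C(=O)N2[C@@H](Cc3ccccc3)COC2=O)cc1OC
A5 | alternative 3 | (E)-3-(3,4-dimethoxyphenyl)-3-(3,4,5-trimethoxyphenyl)prop-2-en-1-yl prop-2-ynoate | COc1ccc(/C(=C\COC(=O)C#C)c2cc(OC)c(OC)c(OC)c2)cc1OC
A6 | alternative 3 | (3aS,4R)-4-(3,4-dimethoxyphenyl)-5,6,7-trimethoxy-3a,4-dihydronaphtho[2,3-c]furan-1(3H)-one | COc1ccc([C@@H]2c3c(cc(OC)c(OC)c3OC)C=C3C(=O)OC[C@@H]23)cc1OC
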